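Ring C is closed last, between C2 and C3. C4 is carried as a ketone, so that C3, flanked by the C4 carbonyl and ring B, is an enol carbon, and C2 is present from the start as the CH2 of the methylthiomethyl ether that protects O1 of ring A. In the key step S-methylation turns this O,S-acetal into an aryloxymethyl cation equivalent, which the silyl enol ether of the open-chain deoxybenzoin captures at C3 to give the isoflavanone in one operation. The same C4 ketone keeps C3 epimerisable, so a ruthenium transfer hydrogenation with dynamic kinetic resolution and in-situ deoxygenation then fixes (3R).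

Key step: step 9

Remark: isoflavan numbering is used throughout (O1, C2, C3, C4; ring A = C4a to C8a; ring B primed), and the target SMILES is read as the (3R) enantiomer.

Step 1
Reactants: 1 2,4-dihydroxyacetophenone
Product: 2 1-[2-hydroxy-4-(methoxymethoxy)phenyl]ethanone
Conditions: MOMCl (1.1 equiv), K2CO3, acetone, 0 °C → rt
Reagents that add atoms: chloromethyl methyl ether (MOMCl), COCCl
Why: Williamson-type MOM protection in which the 2-OH is tied up in a hydrogen bond to the acetyl group, so that only the more acidic para-hydroxyl at C4 should react.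

Step 2
Reactants: 2 1-[2-hydroxy-4-(methoxymethoxy)phenyl]ethanone
Product: 3 1-[5-bromo-2-hydroxy-4-(methoxymethoxy)phenyl]ethanone
Conditions: NBS (1.0 equiv), MeCN, 0 °C
Reagents that add atoms: N-bromosuccinimide, O=C1CCC(=O)N1Br
Why: Electrophilic aromatic bromination, expected at C5 because this carbon is para to the free phenol and ortho to the OMOM group whereas C3 is crowded between two oxygen substituents.

Step 3
Reactants: 3 1-[5-bromo-2-hydroxy-4-(methoxymethoxy)phenyl]ethanone
Product: 4 1-[2-hydroxy-4-(methoxymethoxy)-5-(3-methylbut-2-en-1-yl)phenyl]ethanone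
Conditions: tributyl(prenyl)stannane (1.3 equiv), Pd(PPh3)4 (5 mol %), DMF, 100 °C
Reagents that add atoms: tributyl(3-methylbut-2-en-1-yl)stannane, CCCC[Sn](CCCC)(CCCC)CC=C(C)C
Why: Stille cross-coupling of the aryl bromide with an allylic stannane under neutral conditions that tolerate the free phenol and the ketone, with bond formation expected at the unsubstituted allyl terminus to give the linear prenyl group.

Step 4
Reactants: 4 1-[2-hydroxy-4-(methoxymethoxy)-5-(3-methylbut-2-en-1-yl)phenyl]ethanone
Product: 5 1-{4-(methoxymethoxy)-5-(3-methylbut-2-en-1-yl)-2-[(methylsulfanyl)methoxy]phenyl}ethanone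
Conditions: NaH (1.05 equiv), NaI (cat.), ClCH2SMe (1.2 equiv), DMF, 0 °C → rt
Reagents that add atoms: chloromethyl methyl sulfide, CSCCl
Why: Williamson etherification of the sodium phenoxide (the only site deprotonated by one equivalent of base), which protects O1 for step 8 and installs the CH2 carbon that becomes C2.

Step 5
Reactants: 6 4-bromoresorcinol (4-bromobenzene-1,3-diol)
Product: 7 2-bromo-5-(methoxymethoxy)phenol
Conditions: NaH (2.1 equiv), DMF, 0 °C; MOMCl (1.0 equiv), −20 °C; aq. NH4Cl
Reagents that add atoms: chloromethyl methyl ether (MOMCl), COCCl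
Why: Selective mono-alkylation of the bis-phenoxide, in which the oxygen para to bromine is the more basic and less hindered one and should take the single equivalent of MOMCl, the minor regioisomer and the bis-ether being removable by chromatography.

Step 6
Reactants: 7 2-bromo-5-(methoxymethoxy)phenol
Product: 8 1-bromo-4-(methoxymethoxy)-2-[(2-methylbut-3-yn-2-yl)oxy]benzene
Conditions: 3-chloro-3-methylbut-1-yne (1.5 equiv), DBU (1.3 equiv), CuCl2 (1 mol %), MeCN, 0 °C
Reagents that add atoms: 3-chloro-3-methylbut-1-yne, CC(C)(Cl)C#C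
Why: Copper-catalysed O-propargylation of a phenol with a tertiary propargylic chloride, a mild method that alkylates hindered ortho-substituted phenols and leaves the MOM ether and the aryl bromide untouched.

Step 7
Reactants: 8 1-bromo-4-(methoxymethoxy)-2-[(2-methylbut-3-yn-2-yl)oxy]benzene
Product: 9 8-bromo-5-(methoxymethoxy)-2,2-dimethyl-2H-chromene
Conditions: N,N-diethylaniline, 180 °C
Reagents that add atoms: none
Why: Aryl propargyl ether Claisen rearrangement followed by 1,5-hydrogen shift and oxa-6π electrocyclisation, which can only engage the free ortho carbon between the two oxygen substituents because the other ortho position carries bromine.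

Step 8
Reactants: 5 1-{4-(methoxymethoxy)-5-(3-methylbut-2-en-1-yl)-2-[(methylsulfanyl)methoxy]phenyl}ethanone; 9 8-bromo-5-(methoxymethoxy)-2,2-dimethyl-2H-chromene
Product: 10 2-[5-(methoxymethoxy)-2,2-dimethyl-2H-chromen-8-yl]-1-{4-(methoxymethoxy)-5-(3-methylbut-2-en-1-yl)-2-[(methylsulfanyl)methoxy]phenyl}ethanone
Conditions: Pd2(dba)3 (2.5 mol %), XPhos (6 mol %), NaOtBu (2.2 equiv), toluene, 80 °C; aq. NH4Cl
Reagents that add atoms: none
Why: Palladium-catalysed α-arylation of a methyl ketone enolate with an aryl bromide, in which the more acidic deoxybenzoin product is stored as its enolate (which disfavours a second arylation) and the MOM ethers, the thioacetal, the prenyl group and the chromene are inert to the alkoxide base.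

Step 9
Reactants: 10 2-[5-(methoxymethoxy)-2,2-dimethyl-2H-chromen-8-yl]-1-{4-(methoxymethoxy)-5-(3-methylbut-2-en-1-yl)-2-[(methylsulfanyl)methoxy]phenyl}ethanone
Product: 13 (±)-7-(methoxymethoxy)-3-[5-(methoxymethoxy)-2,2-dimethyl-2H-chromen-8-yl]-6-(3-methylbut-2-en-1-yl)chroman-4-one, via silyl enol ether 11 (not isolated), via sulfonium triflate 12 (not isolated)
Conditions: TIPSOTf (1.2 equiv), Et3N (1.3 equiv), CH2Cl2, 0 °C → rt; then MeOTf (1.5 equiv), 2,6-di-tert-butyl-4-methylpyridine (0.5 equiv), −20 °C → rt; aq. NaHCO3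
Reagents that add atoms: none
Why: Triethylamine and TIPSOTf first convert the C4 ketone into the (Z)-silyl enol ether 11, which blocks the carbonyl oxygen and leaves C3 as the only nucleophilic carbon; MeOTf then methylates the thioether sulfur to sulfonium 12, whose O1–CH2 carbon (an aryloxymethyl cation equivalent) is attacked by C3 with loss of dimethyl sulfide, and the silyl group leaves the resulting silyloxocarbenium ion as TIPSOTf to return the ketone. The closest known reaction types are the MeOTf activation of thioglycosides (O,S-acetals) for C-glycosylation with silyl enol ethers and the C-alkoxymethylation of deoxybenzoin enolates by chloromethyl ethers, so the step is an intramolecular Mukaiyama-type alkylation. Ring C closes in a 6-(enolendo)-exo-tet mode, a favoured geometry in which the enol π-system at C3 reaches the backside of the C2–S bond once the enol unit twists out of the plane of ring A. C3 is created as a racemate without control, which is intended because the centre stays epimerisable beside the C4 ketone and is set in step 10. The step needs C- instead of O-alkylation and methylation at sulfur instead of at oxygen or at the alkenes: silylation of the enol oxygen secures the first, the much higher nucleophilicity of a dialkyl sulfide toward MeOTf secures the second, and the bulky silyl triflate that is released in a buffered medium should spare the MOM acetals, the prenyl group and the chromene.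

Step 10
Reactants: 13 (±)-7-(methoxymethoxy)-3-[5-(methoxymethoxy)-2,2-dimethyl-2H-chromen-8-yl]-6-(3-methylbut-2-en-1-yl)chroman-4-one
Product: 15 (3R)-7-(methoxymethoxy)-3-[5-(methoxymethoxy)-2,2-dimethyl-2H-chromen-8-yl]-6-(3-methylbut-2-en-1-yl)chromane, via cis-isoflavan-4-ol 14 (not isolated)
Conditions: RuCl[(R,R)-TsDPEN](p-cymene) (5 mol %), HCO2H/Et3N (5:2), EtOAc, 45 °C
Reagents that add atoms: none
Why: Noyori–Ikariya asymmetric transfer hydrogenation with dynamic kinetic resolution, run as the domino reduction/deoxygenation known for racemic isoflavanones, in which the C3 epimers interconvert through the enol, the (R,R)-catalyst delivers hydride to C4 anti to the C3 aryl group of the faster-reacting (3R)-ketone to give cis-(3R,4R)-14, and this electron-rich benzylic alcohol (ortho to O1, para to the C7 oxygen) ionises in the formic acid medium and is reduced by hydride without touching C3, the prenyl group or the chromene.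

Step 11
Reactants: 15 (3R)-7-(methoxymethoxy)-3-[5-(methoxymethoxy)-2,2-dimethyl-2H-chromen-8-yl]-6-(3-methylbut-2-en-1-yl)chromane
Product: 16 (3R)-3-(5-hydroxy-2,2-dimethyl-2H-chromen-8-yl)-6-(3-methylbut-2-en-1-yl)chroman-7-ol (target)
Conditions: HCl (2 M aq.), MeOH/THF, rt → 40 °C
Reagents that add atoms: none
Why: Acid-catalysed methanolysis of the two MOM acetals under dilute conditions of the kind used for ortho-prenylphenols and 2,2-dimethylchromenes, which leaves the non-acidic C3 stereocentre untouched.

Compound list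
1 | 2,4-dihydroxyacetophenone | CC(=O)c1ccc(O)cc1O | starting material
2 | 1-[2-hydroxy-4-(methoxymethoxy)phenyl]ethanone | CC(=O)c1ccc(OCOC)cc1O | intermediate
3 | 1-[5-bromo-2-hydroxy-4-(methoxymethoxy)phenyl]ethanone | CC(=O)c1cc(Br)c(OCOC)cc1O | intermediate
4 | 1-[2-hydroxy-4-(methoxymethoxy)-5-(3-methylbut-2-en-1-yl)phenyl]ethanone | CC(=O)c1cc(CC=C(C)C)c(OCOC)cc1O | intermediate
5 | 1-{4-(methoxymethoxy)-5-(3-methylbut-2-en-1-yl)-2-[(methylsulfanyl)methoxy]phenyl}ethanone | CC(=O)c1cc(CC=C(C)C)c(OCOC)cc1OCSC | intermediate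
6 | 4-bromoresorcinol (4-bromobenzene-1,3-diol) | Oc1ccc(Br)c(O)c1 | starting material
7 | 2-bromo-5-(methoxymethoxy)phenol | COCOc1ccc(Br)c(O)c1 | intermediate
8 | 1-bromo-4-(methoxymethoxy)-2-[(2-methylbut-3-yn-2-yl)oxy]benzene | COCOc1ccc(Br)c(OC(C)(C)C#C)c1 | intermediate
9 | 8-bromo-5-(methoxymethoxy)-2,2-dimethyl-2H-chromene | COCOc1ccc(Br)c2OC(C)(C)C=Cc12 | intermediate
10 | 2-[5-(methoxymethoxy)-2,2-dimethyl-2H-chromen-8-yl]-1-{4-(methoxymethoxy)-5-(3-methylbut-2-en-1-yl)-2-[(methylsulfanyl)methoxy]phenyl}ethanone (MTM-protected deoxybenzoin) | CSCOc1cc(OCOC)c(CC=C(C)C)cc1C(=O)Cc1ccc(OCOC)c2C=CC(C)(C)Oc12 | intermediate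
11 | (Z)-triisopropylsilyl enol ether of 10 (silyloxy group on C4, double bond C3=C4) | CSCOc1cc(OCOC)c(CC=C(C)C)cc1/C(O[Si](C(C)C)(C(C)C)C(C)C)=C/c1ccc(OCOC)c2C=CC(C)(C)Oc12 | intermediate (not isolated)
12 | S-methylated 11: aryloxymethyl(dimethyl)sulfonium triflate | C[S+](C)COc1cc(OCOC)c(CC=C(C)C)cc1/C(O[Si](C(C)C)(C(C)C)C(C)C)=C/c1ccc(OCOC)c2C=CC(C)(C)Oc12.[O-]S(=O)(=O)C(F)(F)F | intermediate (not isolated)
13 | (±)-7-(methoxymethoxy)-3-[5-(methoxymethoxy)-2,2-dimethyl-2H-chromen-8-yl]-6-(3-methylbut-2-en-1-yl)chroman-4-one | COCOc1cc2OCC(c3ccc(OCOC)c4C=CC(C)(C)Oc34)C(=O)c2cc1CC=C(C)C | intermediate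
14 | (3R,4R)-7-(methoxymethoxy)-3-[5-(methoxymethoxy)-2,2-dimethyl-2H-chromen-8-yl]-6-(3-methylbut-2-en-1-yl)chroman-4-ol (cis) | CC(C)=CCc1cc2c(cc1OCOC)OC[C@@H](c1ccc(OCOC)c3c1OC(C)(C)C=C3)[C@H]2O | intermediate (not isolated)
15 | (3R)-7-(methoxymethoxy)-3-[5-(methoxymethoxy)-2,2-dimethyl-2H-chromen-8-yl]-6-(3-methylbut-2-en-1-yl)chromane | CC(C)=CCc1cc2c(cc1OCOC)OC[C@@H](c1ccc(OCOC)c3c1OC(C)(C)C=C3)C2 | intermediate
16 | (3R)-3-(5-hydroxy-2,2-dimethyl-2H-chromen-8-yl)-6-(3-methylbut-2-en-1-yl)chroman-7-ol | CC(C)=CCc1cc2c(cc1O)OC[C@@H](c1ccc(O)c3c1OC(C)(C)C=C3)C2 | target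

Total step count: 11. Longest linear sequence: 8 steps (steps 1 to 4, then 8 to 11).

Steps most likely to fail

Step 9. The cation may be captured at oxygen instead of at C3: if enol silylation is incomplete, the ketone oxygen closes a dioxine ring. The silyl triflate may also strip MOM groups. The fallback sets out from 10, makes the O-alkylation the route and comes back at 13. Compound 10 is treated with MeOTf and 2,6-di-tert-butyl-4-methylpyridine alone (CH2Cl2, 0 °C), so that the ketone oxygen displaces dimethyl sulfide and deprotonation gives the enol acetal (Z)-7-(methoxymethoxy)-4-{[5-(methoxymethoxy)-2,2-dimethyl-2H-chromen-8-yl]methylidene}-6-(3-methylbut-2-en-1-yl)-4H-1,3-benzodioxine F1. This is rearranged with Me2AlCl (CH2Cl2, −78 → 0 °C) in a Petasis–Ferrier rearrangement: cleavage of the C2–O bond on the enol side gives an aluminium enolate and an aryloxymethyl cation, which recombine at C3 to form the C2–C3 bond and isoflavanone 13.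

Step 10. The reduction may stall at the carbinol, or the C4 cation may lose the C3 proton, which would erase the stereocentre through an achiral chromene. The fallback sets out from 13, replaces the ionic deoxygenation by a radical one and comes back at 15. Compound 13 is reduced with the same catalyst and HCO2Na in EtOAc/water at room temperature and the cis-alcohol 14 is isolated. It is converted with 1,1'-thiocarbonyldiimidazole into O-[(3R,4R)-7-(methoxymethoxy)-3-[5-(methoxymethoxy)-2,2-dimethyl-2H-chromen-8-yl]-6-(3-methylbut-2-en-1-yl)chroman-4-yl] 1H-imidazole-1-carbothioate F2. Reduction with (Me3Si)3SiH and Et3B/air at room temperature (Barton–McCombie deoxygenation) should give 15 without a cation at C4.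

Step 8. The thioether may bind palladium and slow the catalytic cycle, and the product enolate may be arylated a second time. The fallback sets out from 4 and 9, makes the C–C union before sulfur is introduced and under fluoride instead of alkoxide activation, and comes back at 10. Compound 4 is bis-silylated (TMSCl, NaI, Et3N, MeCN) to trimethyl({1-[4-(methoxymethoxy)-5-(3-methylbut-2-en-1-yl)-2-(trimethylsilyloxy)phenyl]ethenyl}oxy)silane F3. This is arylated with 9 under Pd(dba)2, P(t-Bu)3, ZnF2 and CsF in DMF at 80 °C (arylation of a silyl enol ether). Aqueous work-up gives 1-[2-hydroxy-4-(methoxymethoxy)-5-(3-methylbut-2-en-1-yl)phenyl]-2-[5-(methoxymethoxy)-2,2-dimethyl-2H-chromen-8-yl]ethanone F4, whose sodium phenoxide (NaH, 1.0 equiv, DMF, 0 °C) is alkylated with chloromethyl methyl sulfide to give 10.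

Further compounds
F1 | step 9 | (Z)-7-(methoxymethoxy)-4-{[5-(methoxymethoxy)-2,2-dimethyl-2H-chromen-8-yl]methylidene}-6-(3-methylbut-2-en-1-yl)-4H-1,3-benzodioxine | COCOc1cc2OCO/C(=C\c3ccc(OCOC)c4C=CC(C)(C)Oc34)c2cc1CC=C(C)C
F2 | step 10 | O-[(3R,4R)-7-(methoxymethoxy)-3-[5-(methoxymethoxy)-2,2-dimethyl-2H-chromen-8-yl]-6-(3-methylbut-2-en-1-yl)chroman-4-yl] 1H-imidazole-1-carbothioate | CC(C)=CCc1cc2c(cc1OCOC)OC[C@@H](c1ccc(OCOC)c3c1OC(C)(C)C=C3)[C@H]2OC(=S)n1ccnc1
F3 | step 8 | trimethyl({1-[4-(methoxymethoxy)-5-(3-methylbut-2-en-1-yl)-2-(trimethylsilyloxy)phenyl]ethenyl}oxy)silane | C=C(O[Si](C)(C)C)c1cc(CC=C(C)C)c(OCOC)cc1O[Si](C)(C)C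
F4 | step 8 | 1-[2-hydroxy-4-(methoxymethoxy)-5-(3-methylbut-2-en-1-yl)phenyl]-2-[5-(methoxymethoxy)-2,2-dimethyl-2H-chromen-8-yl]ethanone | CC(C)=CCc1cc(C(=O)Cc2ccc(OCOC)c3C=CC(C)(C)Oc23)c(O)cc1OCOC
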